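**Plan**
Numbering: ring O1, C2 (lactone C=O), C3 (acyl-bearing), C4 (enol C–OH), C5 (CH2), C6 (CHMe); side chain C1' (ketone) to C12'.
Retrosynthesis: after masking the 1,3-diol as an acetonide, O1–C6 and C2–C3 are cut together, which removes O1–C2(=O) as CO2. This carbonyl lies between C3, the acidic carbon flanked by the C4 and C1' carbonyls, and C6, a secondary carbinol carbon, so an open-chain C1'/C4 diketone with a tosylate on C6 can take up CO2 by C-carboxylation and close by carboxylate displacement.
The diketone is cut further at the C4 oxygen (ynone hydration), at C3–C1' (acetylide plus aldehyde), at C6'=C7' (cross-metathesis) and at C8'–vinyl (cuprate opening of an epoxy alcohol).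
Forward: the C7'–C12' stereotriad and the citronellal-derived C1'–C6' aldehyde are joined by metathesis; the chain is extended with an alkynyl tosylate, oxidised and hydrated; the CO2 annulation forms the only ring; the acetonide is removed last.
Stereochemistry: C10' from (S)-2-methylbutan-1-ol; C9' from Sharpless epoxidation and C8' from the invertive vinyl opening; C4' from (R)-citronellal; C6 from (S)-pent-4-yn-2-ol with inversion in the CO2 step; the E-alkene from metathesis.

Key step: step 13

Remark: β-dicarbonyl and tricarbonyl compounds are written in one tautomeric form (diketo for 18 and 19, C4-enol for 20 and 21); (S)-pent-4-yn-2-ol is taken as a commercial chiral-pool alcohol.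

**Route**

Step 1
Reactants: 1 (S)-2-methylbutan-1-ol
Product: 3 ethyl (2E,4S)-4-methylhex-2-enoate, via (S)-2-methylbutanal 2 (not isolated)
Conditions: PhI(OAc)2, TEMPO (cat.), CH2Cl2, rt; then Ph3P=CHCO2Et, rt
Reagents that add atoms: ethyl (triphenylphosphoranylidene)acetate, CCOC(=O)C=P(c1ccccc1)(c1ccccc1)c1ccccc1
Why: TEMPO/PhI(OAc)2 oxidation followed in the same flask by Wittig olefination with the stabilised ylide should give the (E)-enoate, and using the α-branched aldehyde without isolation protects the C10' centre taken from the chiral pool.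

Step 2
Reactants: 3 ethyl (2E,4S)-4-methylhex-2-enoate
Product: 4 (2E,4S)-4-methylhex-2-en-1-ol
Conditions: i-Bu2AlH (2.2 equiv), CH2Cl2, −78 → 0 °C
Reagents that add atoms: none
Why: 1,2-reduction of the enoate by diisobutylaluminium hydride should give the allylic alcohol without touching the alkene or the stereocentre.

Step 3
Reactants: 4 (2E,4S)-4-methylhex-2-en-1-ol
Product: 5 [(2R,3R)-3-[(2S)-butan-2-yl]oxiran-2-yl]methanol
Conditions: Ti(OiPr)4 (10 mol %), D-(−)-diethyl tartrate (12 mol %), t-BuOOH, 4 Å MS, CH2Cl2, −20 °C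
Reagents that add atoms: tert-butyl hydroperoxide, CC(C)(C)OO
Why: Katsuki–Sharpless asymmetric epoxidation of the (E)-allylic alcohol with the D-tartrate ligand should deliver oxygen to the face that gives the (2R,3R)-epoxide under reagent control, which fixes C9'.

Step 4
Reactants: 5 [(2R,3R)-3-[(2S)-butan-2-yl]oxiran-2-yl]methanol
Product: 6 (2S,3R,4S)-2-ethenyl-4-methylhexane-1,3-diol
Conditions: CH2=CHMgBr (4 equiv), CuI (10 mol %), THF/Et2O, −30 → 0 °C
Reagents that add atoms: vinylmagnesium bromide, C=C[Mg]Br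
Why: copper-catalysed SN2 opening of the 2,3-epoxy alcohol by the vinyl Grignard reagent should occur at C2, because C3 is shielded by the sec-butyl group, with inversion, which sets C8' anti to the C9' hydroxyl.

Step 5
Reactants: 6 (2S,3R,4S)-2-ethenyl-4-methylhexane-1,3-diol
Product: 7 (4R,5S)-4-[(2S)-butan-2-yl]-5-ethenyl-2,2-dimethyl-1,3-dioxane
Conditions: Me2C(OMe)2, PPTS (cat.), CH2Cl2, rt
Reagents that add atoms: 2,2-dimethoxypropane, COC(C)(C)OC
Why: acid-catalysed transketalisation should tie the 1,3-diol into the trans-4,5-disubstituted dioxane acetonide, which survives the basic, oxidative and metathesis steps that follow.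

Step 6
Reactants: 8 (R)-citronellal [(3R)-3,7-dimethyloct-6-enal]
Product: 9 (4R)-4,8-dimethylnona-1,7-diene
Conditions: Ph3PCH3Br, KOtBu, THF, 0 °C → rt
Reagents that add atoms: methyltriphenylphosphonium bromide, C[P+](c1ccccc1)(c1ccccc1)c1ccccc1.[Br-]
Why: Wittig methylenation of the aldehyde should give the terminal alkene that later becomes C6', and the β-stereocentre (future C4') is not enolisable.

Step 7
Reactants: 9 (4R)-4,8-dimethylnona-1,7-diene
Product: 11 (4R)-4-methylhept-6-enal, via trisubstituted epoxide 10 (not isolated)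
Conditions: mCPBA (1.0 equiv), CH2Cl2, 0 °C; then H5IO6, THF/H2O, 0 °C → rt
Reagents that add atoms: 3-chloroperbenzoic acid, OOC(=O)c1cccc(Cl)c1
Why: Prilezhaev epoxidation should select the electron-rich trisubstituted alkene over the monosubstituted one, and periodic acid should then cleave the epoxide through its diol to the aldehyde and acetone.

Step 8
Reactants: 7 (4R,5S)-4-[(2S)-butan-2-yl]-5-ethenyl-2,2-dimethyl-1,3-dioxane, 11 (4R)-4-methylhept-6-enal (3 equiv)
Product: 12 (4R,6E)-7-[(4R,5S)-4-[(2S)-butan-2-yl]-2,2-dimethyl-1,3-dioxan-5-yl]-4-methylhept-6-enal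
Conditions: second-generation Hoveyda–Grubbs catalyst RuCl2(=CH-C6H4-2-OiPr)(H2IMes) (5 mol %), CH2Cl2, 40 °C
Reagents that add atoms: none
Why: olefin cross-metathesis between the slowly dimerising allylic-branched alkene 7 and an excess of the unhindered alkene 11 should give the cross product, with the (E)-geometry favoured thermodynamically next to the branched C8'.

Step 9
Reactants: 13 (S)-pent-4-yn-2-ol
Product: 14 (2S)-pent-4-yn-2-yl 4-methylbenzenesulfonate
Conditions: TsCl, pyridine, CH2Cl2, 0 °C → rt
Reagents that add atoms: p-toluenesulfonyl chloride, Cc1ccc(cc1)S(Cl)(=O)=O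
Why: O-sulfonylation should install the leaving group on the future C6 with retention, since the C–O bond is not touched.

Step 10
Reactants: 14 (2S)-pent-4-yn-2-yl 4-methylbenzenesulfonate, 12 (4R,6E)-7-[(4R,5S)-4-[(2S)-butan-2-yl]-2,2-dimethyl-1,3-dioxan-5-yl]-4-methylhept-6-enal
Product: 16 (2S,6RS,9R,11E)-12-[(4R,5S)-4-[(2S)-butan-2-yl]-2,2-dimethyl-1,3-dioxan-5-yl]-6-hydroxy-9-methyldodec-11-en-4-yn-2-yl 4-methylbenzenesulfonate, via lithium acetylide 15 (not isolated)
Conditions: 14, n-BuLi, THF, −78 °C; then 12, −78 °C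
Reagents that add atoms: none
Why: 1,2-addition of the lithium acetylide to the aldehyde should form the C3–C1' bond, since deprotonation of the terminal alkyne at −78 °C is much faster than any attack on the secondary tosylate, and the new carbinol centre is removed in the next step.

Step 11
Reactants: 16 the propargylic alcohol of step 10
Product: 17 (2S,9R,11E)-12-[(4R,5S)-4-[(2S)-butan-2-yl]-2,2-dimethyl-1,3-dioxan-5-yl]-9-methyl-6-oxododec-11-en-4-yn-2-yl 4-methylbenzenesulfonate
Conditions: Dess–Martin periodinane, pyridine, CH2Cl2, 0 °C → rt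
Reagents that add atoms: none
Why: Dess–Martin oxidation of the propargylic alcohol should give the ynone under buffered, non-basic conditions that spare the acetonide and the tosylate.

Step 12
Reactants: 17 the ynone of step 11
Product: 18 (2S,9R,11E)-12-[(4R,5S)-4-[(2S)-butan-2-yl]-2,2-dimethyl-1,3-dioxan-5-yl]-9-methyl-4,6-dioxododec-11-en-2-yl 4-methylbenzenesulfonate
Conditions: Ph3PAuNTf2 (2 mol %), H2O (10 equiv), 1,4-dioxane, 40 °C
Reagents that add atoms: water, O
Why: gold-catalysed hydration of the ynone should place water on the β-alkyne carbon (C4), the conjugate position, and give the 1,3-diketone under neutral conditions that avoid elimination of the β-tosyloxy group.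

Step 13
Reactants: 18 the 1,3-diketone tosylate of step 12
Product: 20 (6R)-3-[(4R,6E)-7-[(4R,5S)-4-[(2S)-butan-2-yl]-2,2-dimethyl-1,3-dioxan-5-yl]-4-methylhept-6-enoyl]-4-hydroxy-6-methyl-5,6-dihydro-2H-pyran-2-one, via C3-carboxylate 19 (not isolated)
Conditions: CO2 (5 bar), Mg(OTf)2 (1.5 equiv), i-Pr2NEt (3 equiv), MeCN, 25 → 50 °C; then cold aq. citric acid
Reagents that add atoms: carbon dioxide, O=C=O
Why: Proposed new method: i-Pr2NEt and Mg(OTf)2 convert the 1,3-diketone into its magnesium diketonate, whose only nucleophilic carbon (C3, between the C1' and C4 carbonyls) adds to CO2, and the C3 carboxylate so formed displaces the C6 tosylate, so that CO2 becomes the lactone unit O1–C2(=O) with O1 on C6 and C2 on C3. The closest known reaction types are the C-carboxylation of magnesium ketone enolates with CO2 (Stiles and Rathke conditions), the carboxylative cyclisation of amines bearing an alkyl sulfonate or halide to cyclic carbamates, and the silver-catalysed capture of CO2 by ketone enolates with cyclisation onto an alkyne. The dihydropyranone ring closes by 6-exo-tet attack of a carboxylate oxygen on C6. The C6 stereocentre is set by stereospecific SN2 inversion of the (S)-tosylate, whose configuration comes from (S)-pent-4-yn-2-ol, and this should give (6R). The step needs alkylation of the carboxylate oxygen to win over alkylation of a diketonate oxygen (which would give a 2,3-dihydropyran-4-one) and over loss of the tosylate to the enone: magnesium chelation holds both diketone oxygens in the U-shaped form turned away from C6 and points the C3 substituent towards C5–C6, the monoanionic chelate is a poor trigger for E1cB elimination, and the halide-free magnesium salt excludes a double inversion through a C6 halide. Uncyclised carboxylate should simply lose CO2 on work-up and return 18, while the strongly acidic tricarbonyl product is the thermodynamic sink.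

Step 14
Reactants: 20 the acetonide-protected acylpyranone of step 13
Product: 21 (6R)-4-hydroxy-3-[(4R,6E,8S,9R,10S)-9-hydroxy-8-(hydroxymethyl)-4,10-dimethyldodec-6-enoyl]-6-methyl-5,6-dihydro-2H-pyran-2-one
Conditions: AcOH/THF/H2O (3:1:1), 40 °C
Reagents that add atoms: none
Why: acid-catalysed acetal hydrolysis should free the 1,3-diol, and the enolised 3-acyl-4-hydroxy-dihydropyranone is stable to aqueous acetic acid, so C6 is not opened or epimerised.

**Compound list**
1 | (S)-2-methylbutan-1-ol | CC[C@H](C)CO | starting material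
2 | (S)-2-methylbutanal | CC[C@H](C)C=O | intermediate
3 | ethyl (2E,4S)-4-methylhex-2-enoate | CC[C@H](C)/C=C/C(=O)OCC | intermediate
4 | (2E,4S)-4-methylhex-2-en-1-ol | CC[C@H](C)/C=C/CO | intermediate
5 | [(2R,3R)-3-[(2S)-butan-2-yl]oxiran-2-yl]methanol | CC[C@H](C)[C@H]1O[C@@H]1CO | intermediate
6 | (2S,3R,4S)-2-ethenyl-4-methylhexane-1,3-diol | CC[C@H](C)[C@@H](O)[C@@H](C=C)CO | intermediate
7 | (4R,5S)-4-[(2S)-butan-2-yl]-5-ethenyl-2,2-dimethyl-1,3-dioxane | CC[C@H](C)[C@H]1OC(C)(C)OC[C@@H]1C=C | intermediate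
8 | (R)-citronellal, (3R)-3,7-dimethyloct-6-enal | C[C@H](CCC=C(C)C)CC=O | starting material
9 | (4R)-4,8-dimethylnona-1,7-diene | C=CC[C@H](C)CCC=C(C)C | intermediate
10 | 2,2-dimethyl-3-[(3R)-3-methylhex-5-en-1-yl]oxirane (both epimers at the oxirane carbon) | C=CC[C@H](C)CCC1OC1(C)C | intermediate
11 | (4R)-4-methylhept-6-enal | C=CC[C@H](C)CCC=O | intermediate
12 | (4R,6E)-7-[(4R,5S)-4-[(2S)-butan-2-yl]-2,2-dimethyl-1,3-dioxan-5-yl]-4-methylhept-6-enal | CC[C@H](C)[C@H]1OC(C)(C)OC[C@@H]1/C=C/C[C@H](C)CCC=O | intermediate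
13 | (S)-pent-4-yn-2-ol | C[C@H](O)CC#C | starting material
14 | (2S)-pent-4-yn-2-yl 4-methylbenzenesulfonate | C#CC[C@H](C)OS(=O)(=O)c1ccc(C)cc1 | intermediate
15 | lithium acetylide of 14, (4S)-4-(tosyloxy)pent-1-yn-1-yllithium | [Li]C#CC[C@H](C)OS(=O)(=O)c1ccc(C)cc1 | intermediate
16 | (2S,6RS,9R,11E)-12-[(4R,5S)-4-[(2S)-butan-2-yl]-2,2-dimethyl-1,3-dioxan-5-yl]-6-hydroxy-9-methyldodec-11-en-4-yn-2-yl 4-methylbenzenesulfonate | CC[C@H](C)[C@H]1OC(C)(C)OC[C@@H]1/C=C/C[C@H](C)CCC(O)C#CC[C@H](C)OS(=O)(=O)c1ccc(C)cc1 | intermediate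
17 | (2S,9R,11E)-12-[(4R,5S)-4-[(2S)-butan-2-yl]-2,2-dimethyl-1,3-dioxan-5-yl]-9-methyl-6-oxododec-11-en-4-yn-2-yl 4-methylbenzenesulfonate | CC[C@H](C)[C@H]1OC(C)(C)OC[C@@H]1/C=C/C[C@H](C)CCC(=O)C#CC[C@H](C)OS(=O)(=O)c1ccc(C)cc1 | intermediate
18 | (2S,9R,11E)-12-[(4R,5S)-4-[(2S)-butan-2-yl]-2,2-dimethyl-1,3-dioxan-5-yl]-9-methyl-4,6-dioxododec-11-en-2-yl 4-methylbenzenesulfonate | CC[C@H](C)[C@H]1OC(C)(C)OC[C@@H]1/C=C/C[C@H](C)CCC(=O)CC(=O)C[C@H](C)OS(=O)(=O)c1ccc(C)cc1 | intermediate
19 | diketone 18 carrying CO2H on the carbon between the two ketones (C3), present as its magnesium carboxylate and drawn as the free acid | CC[C@H](C)[C@H]1OC(C)(C)OC[C@@H]1/C=C/C[C@H](C)CCC(=O)C(C(=O)O)C(=O)C[C@H](C)OS(=O)(=O)c1ccc(C)cc1 | intermediate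
20 | (6R)-3-[(4R,6E)-7-[(4R,5S)-4-[(2S)-butan-2-yl]-2,2-dimethyl-1,3-dioxan-5-yl]-4-methylhept-6-enoyl]-4-hydroxy-6-methyl-5,6-dihydro-2H-pyran-2-one | CC[C@H](C)[C@H]1OC(C)(C)OC[C@@H]1/C=C/C[C@H](C)CCC(=O)C1=C(O)C[C@@H](C)OC1=O | intermediate
21 | (6R)-4-hydroxy-3-[(4R,6E,8S,9R,10S)-9-hydroxy-8-(hydroxymethyl)-4,10-dimethyldodec-6-enoyl]-6-methyl-5,6-dihydro-2H-pyran-2-one | CC[C@H](C)[C@@H](O)[C@@H](/C=C/C[C@H](C)CCC(=O)C1=C(O)C[C@@H](C)OC1=O)CO | target

**Count**
Total steps: 14. Longest linear sequence: 11 steps (steps 1–5, 8, 10–14).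

**Steps most likely to fail**

Step 13. The carboxylation at C3 may not keep pace with intramolecular alkylation of a diketonate oxygen or with base-induced loss of the tosylate to the enone; the latter would also erode the C6 configuration through a non-stereospecific oxa-Michael closure. The fallback uses known chemistry, sets out from aldehyde 12 and returns at 20. Pinnick oxidation of 12 (NaClO2, NaH2PO4, 2-methylbut-2-ene, t-BuOH/H2O) should give (4R,6E)-7-[(4R,5S)-4-[(2S)-butan-2-yl]-2,2-dimethyl-1,3-dioxan-5-yl]-4-methylhept-6-enoic acid F1. Separately, commercial ethyl (R)-3-hydroxybutanoate is treated with an excess of the lithium enolate of tert-butyl acetate (LDA, THF, −78 → −20 °C) to give tert-butyl (R)-5-hydroxy-3-oxohexanoate F2. This is lactonised with CF3CO2H in CH2Cl2 to (R)-4-hydroxy-6-methyl-5,6-dihydro-2H-pyran-2-one F3. Coupling of F1 with F3 by DCC and DMAP in CH2Cl2 (O-acylation, then DMAP-mediated O-to-C acyl shift) should give 20. Here C6 is carried with retention from the hydroxy ester, and the ring is made by the classical route.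

Step 12. Acid traces from the gold catalyst may hydrolyse the acetonide, or slow hydration may allow loss of the tosylate on prolonged warming. The fallback sets out from ynone 17 and returns at diketone 18. Conjugate addition of diethylamine to 17 (CH2Cl2, rt) should give the enaminone (2S,9R,11E)-4-(diethylamino)-12-[(4R,5S)-4-[(2S)-butan-2-yl]-2,2-dimethyl-1,3-dioxan-5-yl]-9-methyl-6-oxododeca-4,11-dien-2-yl 4-methylbenzenesulfonate F4. Hydrolysis of F4 on moist silica gel or in buffered aqueous AcOH/NaOAc/THF should then give 18 without any metal catalyst.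

Step 4. The vinyl nucleophile may attack C3 as well as C2, which gives poor regioselectivity and a 1,2-diol by-product. The fallback sets out from epoxy alcohol 5 and returns at diol 6, and it replaces steric control by carboxylate-directed control. Oxidation of 5 with RuCl3 (cat.) and NaIO4 (MeCN/CCl4/H2O) should give (2S,3R)-3-[(2S)-butan-2-yl]oxirane-2-carboxylic acid F5. Organocuprates are known to open 2,3-epoxy acids at C2 with inversion, so lithium divinylcuprate should give (2R,3R,4S)-2-ethenyl-3-hydroxy-4-methylhexanoic acid F6. Reduction of F6 with LiAlH4 in THF should give 6.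

**Further compounds**
F1 | step 13 | (4R,6E)-7-[(4R,5S)-4-[(2S)-butan-2-yl]-2,2-dimethyl-1,3-dioxan-5-yl]-4-methylhept-6-enoic acid | CC[C@H](C)[C@H]1OC(C)(C)OC[C@@H]1/C=C/C[C@H](C)CCC(=O)O
F2 | step 13 | tert-butyl (R)-5-hydroxy-3-oxohexanoate | CC(C)(C)OC(=O)CC(=O)C[C@@H](C)O
F3 | step 13 | (R)-4-hydroxy-6-methyl-5,6-dihydro-2H-pyran-2-one | C[C@@H]1CC(O)=CC(=O)O1
F4 | step 12 | (2S,9R,11E)-4-(diethylamino)-12-[(4R,5S)-4-[(2S)-butan-2-yl]-2,2-dimethyl-1,3-dioxan-5-yl]-9-methyl-6-oxododeca-4,11-dien-2-yl 4-methylbenzenesulfonate | CC[C@H](C)[C@H]1OC(C)(C)OC[C@@H]1/C=C/C[C@H](C)CCC(=O)C=C(C[C@H](C)OS(=O)(=O)c1ccc(C)cc1)N(CC)CC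
F5 | step 4 | (2S,3R)-3-[(2S)-butan-2-yl]oxirane-2-carboxylic acid | CC[C@H](C)[C@H]1O[C@@H]1C(=O)O
F6 | step 4 | (2R,3R,4S)-2-ethenyl-3-hydroxy-4-methylhexanoic acid | CC[C@H](C)[C@@H](O)[C@@H](C=C)C(=O)O
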